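**Plan**

- Retrosynthetic cuts: (a) N1'–C7a' of one indole, after stepping back to the indoline oxidation level, which leaves a 2-phenylethylamine picolinamide on C2 of the indoxyl; (b) the bond from C2 to the benzylic carbon (the later C3'), a Michael addition of a 2-(indol-3-yl)indoxyl enolate to β-nitrostyrene; (c) the bond from C2 to C3 of the other indole, a Friedel–Crafts alkylation of indole by 2-bromo-1-acetylindoxyl.
- Feature used: in each indol-3-yl unit N1' is bonded to the benzo carbon C7a'. A CH(Ph)–CH2–NH chain on C2 already holds C3', C3a' (the phenyl ipso carbon), C2' and N1', so the five-membered ring can be closed at N1'–C7a' on an ortho C–H bond of the phenyl ring.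
- Forward order: the indoxyl ring and the first indole are bought. The C2–indole bond is made first, then the quaternary C2 by Michael addition. The nitro group becomes the picolinamide, the indole is masked as its carbamate, the C–H amination closes the new five-membered ring, all N-acyl groups are hydrolysed and MnO2 aromatises the indoline.
- Stereochemistry: the target is achiral because C2 carries two identical indol-3-yl groups. C2 and the benzylic carbon are stereogenic only in intermediates, which are carried as racemic diastereomer mixtures; both centres are erased in the last step.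

Key step: step 7

Remark: 1-acetylindolin-3-one, indole, (E)-β-nitrostyrene and picolinoyl chloride hydrochloride are taken as purchased. The acid chloride replaces the free acid so that the amine can be acylated under aqueous two-phase conditions.

**Route**

Step 1
Reactants: 1 1-acetylindolin-3-one
Product: 2 1-acetyl-2-bromoindolin-3-one (racemic, used crude)
Conditions: Br2 (1.0 equiv), CH2Cl2, 0 °C
Reagents that add atoms: bromine, BrBr
Why: α-Bromination of a ketone through its enol at the only enolisable position, C2, between the ketone and the amide nitrogen; one equivalent at 0 °C should stop at the monobromide.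

Step 2
Reactants: 2 1-acetyl-2-bromoindolin-3-one; 3 indole
Product: 4 1-acetyl-2-(1H-indol-3-yl)indolin-3-one (racemic)
Conditions: indole (2 equiv), NaHCO3 (2 equiv), MeCN, 0 °C to rt, Ar
Reagents that add atoms: none
Why: Friedel–Crafts alkylation (α-amidoalkylation) of indole at its nucleophilic C3 by the doubly activated C2–Br bond (α-bromo ketone and N-acyl N,Br-acetal), with solid NaHCO3 taking up HBr so that indole does not oligomerise; the new stereocentre forms racemic and is not needed.

Step 3
Reactants: 4 1-acetyl-2-(1H-indol-3-yl)indolin-3-one; 5 (E)-β-nitrostyrene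
Product: 6 1-acetyl-2-(1H-indol-3-yl)-2-(2-nitro-1-phenylethyl)indolin-3-one (mixture of racemic diastereomers)
Conditions: Et3N (0.2 equiv), CH2Cl2, rt, Ar
Reagents that add atoms: none
Why: Base-catalysed Michael addition: the C2–H of 4 is acidified by the ketone, the amide nitrogen and the indolyl group, so a tertiary amine should generate the enolate, which adds through carbon to the nitroalkene and sets the quaternary C2; neither new stereocentre is controlled because both disappear later.

Step 4
Reactants: 6 1-acetyl-2-(1H-indol-3-yl)-2-(2-nitro-1-phenylethyl)indolin-3-one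
Product: 7 2-[1-acetyl-2-(1H-indol-3-yl)-3-oxoindolin-2-yl]-2-phenylethan-1-aminium chloride (diastereomer mixture, crude salt taken on at once)
Conditions: Zn dust (10 equiv), 2 M aq HCl, EtOH, 0 °C; filter, concentrate cold
Reagents that add atoms: hydrogen chloride, Cl
Why: Dissolving-metal reduction of an aliphatic nitro group to the amine, run in strong aqueous acid so that the amine stays protonated and cannot attack the C3 ketone or the N-acetyl group.

Step 5
Reactants: 7 2-[1-acetyl-2-(1H-indol-3-yl)-3-oxoindolin-2-yl]-2-phenylethan-1-aminium chloride; 8 picolinoyl chloride hydrochloride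
Product: 9 N-{2-[1-acetyl-2-(1H-indol-3-yl)-3-oxoindolin-2-yl]-2-phenylethyl}picolinamide (diastereomer mixture)
Conditions: 8 (2 equiv), NaHCO3 (excess), CH2Cl2/H2O, 0 °C
Reagents that add atoms: none
Why: Schotten–Baumann N-acylation: the amine freed at the interface should be acylated at once by the acid chloride, and any ring-closed imine formed on neutralisation would be opened to the same keto amide through its N-acyliminium ion and water.

Step 6
Reactants: 9 N-{2-[1-acetyl-2-(1H-indol-3-yl)-3-oxoindolin-2-yl]-2-phenylethyl}picolinamide
Product: 10 N-{2-[1-acetyl-2-(1-tert-butoxycarbonylindol-3-yl)-3-oxoindolin-2-yl]-2-phenylethyl}picolinamide (diastereomer mixture)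
Conditions: Boc2O (1.1 equiv), DMAP (0.1 equiv), MeCN, rt
Reagents that add atoms: di-tert-butyl dicarbonate, CC(C)(C)OC(=O)OC(=O)OC(C)(C)C
Why: DMAP-catalysed carbamoylation, selective with one equivalent of Boc2O for the more acidic indole N–H over the secondary amide N–H, as in the indole protection of tryptophan amides; the carbamate shields the indole from the oxidant of the next step.

Step 7
Reactants: 10 N-{2-[1-acetyl-2-(1-tert-butoxycarbonylindol-3-yl)-3-oxoindolin-2-yl]-2-phenylethyl}picolinamide
Product: 11 1-acetyl-2-(1-tert-butoxycarbonylindol-3-yl)-2-(1-picolinoylindolin-3-yl)indolin-3-one (diastereomer mixture)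
Conditions: Pd(OAc)2 (5 mol %), PhI(OAc)2 (2.5 equiv), toluene, 60 °C, Ar
Reagents that add atoms: none
Why: The deprotonated picolinamide binds divalent palladium through its pyridine and amide nitrogens, acetate-assisted concerted metalation–deprotonation of an ortho C–H bond of the phenyl ring gives a six-membered palladacycle, PhI(OAc)2 oxidises it to tetravalent palladium, and C(sp2)–N reductive elimination forms N1'–C7a' and returns divalent palladium. The closest known reaction type is the picolinamide-directed palladium-catalysed intramolecular C–H amination of 2-arylethylamines to indolines. The five-membered indoline ring is closed by that reductive elimination, formally a ring contraction of the six-membered palladacycle with extrusion of the metal, not by an exo or endo nucleophilic attack. No stereocentre is created, the two existing ones are untouched, and both diastereomers should cyclise because they converge later. The step needs site selectivity for the phenyl ortho C–H over the indole C2'–H and C4'–H bonds, which the six-membered palladacycle (against a seven-membered one) and the deactivating carbamate secure; the two ortho positions are equivalent. It also needs C–N over C–O reductive elimination, which toluene without added acetic acid at moderate temperature should favour.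

Step 8
Reactants: 11 1-acetyl-2-(1-tert-butoxycarbonylindol-3-yl)-2-(1-picolinoylindolin-3-yl)indolin-3-one
Product: 12 2-(1H-indol-3-yl)-2-(indolin-3-yl)indolin-3-one (diastereomer mixture)
Conditions: NaOH (6 equiv), MeOH/THF/H2O, 50 °C, Ar
Reagents that add atoms: none
Why: Hydroxide acyl substitution at three activated N-acyl groups, namely the anilide-type picolinoyl on the indoline, the acetyl on the indoxyl nitrogen (which leaves as a vinylogous amide anion) and the indole carbamate; the quaternary centre has no base-labile bond.

Step 9
Reactants: 12 2-(1H-indol-3-yl)-2-(indolin-3-yl)indolin-3-one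
Product: 13 2,2-bis(3'-indolyl)indoxyl
Conditions: activated MnO2 (10 equiv), CH2Cl2, rt
Reagents that add atoms: none
Why: Dehydrogenation of an N–H indoline to the indole by MnO2, driven by aromatisation; it removes the benzylic stereocentre and makes C2 non-stereogenic, while the 2,2-disubstituted indoxyl and the existing indole offer no oxidisable C–H next to nitrogen.

**Compound list**

1 | 1-acetylindolin-3-one | CC(=O)N1CC(=O)c2ccccc21 | starting material
2 | 1-acetyl-2-bromoindolin-3-one (racemic) | CC(=O)N1C(Br)C(=O)c2ccccc21 | intermediate
3 | indole | c1ccc2[nH]ccc2c1 | starting material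
4 | 1-acetyl-2-(1H-indol-3-yl)indolin-3-one (racemic) | CC(=O)N1C(c2c[nH]c3ccccc23)C(=O)c2ccccc21 | intermediate
5 | (E)-β-nitrostyrene | O=[N+]([O-])/C=C/c1ccccc1 | starting material
6 | 1-acetyl-2-(1H-indol-3-yl)-2-(2-nitro-1-phenylethyl)indolin-3-one (diastereomer mixture) | CC(=O)N1c2ccccc2C(=O)C1(c1c[nH]c2ccccc12)C(C[N+](=O)[O-])c1ccccc1 | intermediate
7 | 2-[1-acetyl-2-(1H-indol-3-yl)-3-oxoindolin-2-yl]-2-phenylethan-1-aminium chloride (diastereomer mixture) | CC(=O)N1c2ccccc2C(=O)C1(c1c[nH]c2ccccc12)C(C[NH3+])c1ccccc1.[Cl-] | intermediate
8 | picolinoyl chloride hydrochloride | O=C(Cl)c1ccccn1.Cl | starting material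
9 | N-{2-[1-acetyl-2-(1H-indol-3-yl)-3-oxoindolin-2-yl]-2-phenylethyl}picolinamide (diastereomer mixture) | O=C(NCC(c1ccccc1)C1(c2c[nH]c3ccccc23)N(C(C)=O)c2ccccc2C1=O)c1ccccn1 | intermediate
10 | N-{2-[1-acetyl-2-(1-tert-butoxycarbonylindol-3-yl)-3-oxoindolin-2-yl]-2-phenylethyl}picolinamide (diastereomer mixture) | O=C(NCC(c1ccccc1)C1(c2cn(C(=O)OC(C)(C)C)c3ccccc23)N(C(C)=O)c2ccccc2C1=O)c1ccccn1 | intermediate
11 | 1-acetyl-2-(1-tert-butoxycarbonylindol-3-yl)-2-(1-picolinoylindolin-3-yl)indolin-3-one (diastereomer mixture) | O=C(c1ccccn1)N1CC(c2ccccc21)C1(c2cn(C(=O)OC(C)(C)C)c3ccccc23)N(C(C)=O)c2ccccc2C1=O | intermediate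
12 | 2-(1H-indol-3-yl)-2-(indolin-3-yl)indolin-3-one (diastereomer mixture) | O=C1c2ccccc2NC1(c1c[nH]c2ccccc12)C1CNc2ccccc21 | intermediate
13 | 2,2-bis(3'-indolyl)indoxyl | O=C1c2ccccc2NC1(c1c[nH]c2ccccc12)c1c[nH]c2ccccc12 | target

**Totals and risks**

Total step count: 9. Longest linear sequence: 9 steps, from 1-acetylindolin-3-one.

Steps most likely to fail:

1. Step 7. The tetravalent palladium intermediate may undergo C–O instead of C–N reductive elimination (ortho-acetoxylation), palladation may be slowed by the crowded quaternary neighbour, or the oxidant may attack the heteroaromatic rings. The fallback closes the same N1'–C7a' bond by intramolecular amidation of an aryl bromide, which needs no oxidant and therefore no indole carbamate. It sets out from compound 4, which is combined under the conditions of step 3 with bought (E)-1-bromo-2-(2-nitrovinyl)benzene F1 to give 1-acetyl-2-[1-(2-bromophenyl)-2-nitroethyl]-2-(1H-indol-3-yl)indolin-3-one F2. Reduction with Zn and aqueous HCl as in step 4 should give 2-[1-acetyl-2-(1H-indol-3-yl)-3-oxoindolin-2-yl]-2-(2-bromophenyl)ethan-1-aminium chloride F3, and acylation with 8 as in step 5 should give N-{2-[1-acetyl-2-(1H-indol-3-yl)-3-oxoindolin-2-yl]-2-(2-bromophenyl)ethyl}picolinamide F4. Goldberg cyclisation (CuI, N,N'-dimethylethane-1,2-diamine, K3PO4, toluene, 90 °C) should then close the ring to 1-acetyl-2-(1H-indol-3-yl)-2-(1-picolinoylindolin-3-yl)indolin-3-one F5. Hydrolysis of F5 under the conditions of step 8 comes back to the route at compound 12.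

2. Step 4. When the amine is released, it may close onto the C3 ketone to a five-membered cyclic imine, or take over the acetyl group from N1, before it is acylated. The fallback makes the ring closure deliberate and sets out from compound 6. Zn in acetic acid at 50 °C should reduce the nitro group and let the amine condense with the ketone, giving 4-acetyl-3a-(1H-indol-3-yl)-3-phenyl-2,3,3a,4-tetrahydropyrrolo[3,2-b]indole F6, in which the nitrogen is no longer a free amine. Acylative ring opening of this 1-pyrroline with 8 in CH2Cl2/aqueous NaHCO3 (N-acyliminium ion, addition of water at the former ketone carbon, collapse of the carbinolamide) comes back to the route at compound 9.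

3. Step 3. The conjugate addition may be slow or reversible at the crowded C2, and the enolate of 4 may be oxidised by traces of air. The fallback builds the quaternary centre in the reverse order and sets out from compound 1. Its amine-catalysed Michael addition to 5 should give 1-acetyl-2-(2-nitro-1-phenylethyl)indolin-3-one F7. Bromination at C2 (Br2, CH2Cl2, 0 °C) should give 1-acetyl-2-bromo-2-(2-nitro-1-phenylethyl)indolin-3-one F8, and Friedel–Crafts alkylation of indole 3 by this tertiary bromide under the conditions of step 2 comes back to the route at compound 6.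

**Further compounds**

F1 | step 7 | (E)-1-bromo-2-(2-nitrovinyl)benzene (bought) | O=[N+]([O-])/C=C/c1ccccc1Br
F2 | step 7 | 1-acetyl-2-[1-(2-bromophenyl)-2-nitroethyl]-2-(1H-indol-3-yl)indolin-3-one (diastereomer mixture) | CC(=O)N1c2ccccc2C(=O)C1(c1c[nH]c2ccccc12)C(C[N+](=O)[O-])c1ccccc1Br
F3 | step 7 | 2-[1-acetyl-2-(1H-indol-3-yl)-3-oxoindolin-2-yl]-2-(2-bromophenyl)ethan-1-aminium chloride (diastereomer mixture) | CC(=O)N1c2ccccc2C(=O)C1(c1c[nH]c2ccccc12)C(C[NH3+])c1ccccc1Br.[Cl-]
F4 | step 7 | N-{2-[1-acetyl-2-(1H-indol-3-yl)-3-oxoindolin-2-yl]-2-(2-bromophenyl)ethyl}picolinamide (diastereomer mixture) | O=C(NCC(c1ccccc1Br)C1(c2c[nH]c3ccccc23)N(C(C)=O)c2ccccc2C1=O)c1ccccn1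
F5 | step 7 | 1-acetyl-2-(1H-indol-3-yl)-2-(1-picolinoylindolin-3-yl)indolin-3-one (diastereomer mixture) | O=C(c1ccccn1)N1CC(c2ccccc21)C1(c2c[nH]c3ccccc23)N(C(C)=O)c2ccccc2C1=O
F6 | step 4 | 4-acetyl-3a-(1H-indol-3-yl)-3-phenyl-2,3,3a,4-tetrahydropyrrolo[3,2-b]indole (diastereomer mixture) | CC(=O)N1c2ccccc2C2=NCC(c3ccccc3)C12c1c[nH]c2ccccc12
F7 | step 3 | 1-acetyl-2-(2-nitro-1-phenylethyl)indolin-3-one (diastereomer mixture) | CC(=O)N1c2ccccc2C(=O)C1C(C[N+](=O)[O-])c1ccccc1
F8 | step 3 | 1-acetyl-2-bromo-2-(2-nitro-1-phenylethyl)indolin-3-one (diastereomer mixture) | CC(=O)N1c2ccccc2C(=O)C1(Br)C(C[N+](=O)[O-])c1ccccc1
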